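Slowness comes first in these flasks: at 0.50 mM of starting material, the coupling partner enters the first coupling at 0.0184 s⁻¹ per unit of partner at the start, while it decays faster than that, at 0.0259 s⁻¹, so each flask must be judged by how much partner the starting material meets before decay takes it.

| setting | epsilon | theta | gamma |
|---|---|---|---|
| starting material | 0.50 mM | 0.50 mM | 0.50 mM |
| coupling partner | 1.30 equiv | 2.60 equiv | 5.20 equiv |
| time | 30 s | 30 s | 30 s |

    starting material + coupling partner → first product (k1 = 36.7 M⁻¹ s⁻¹)
    coupling partner + first product → bis adduct (k2 = 34.6 M⁻¹ s⁻¹)
    starting material + first product → side product (k3 = 3.88 M⁻¹ s⁻¹)
    coupling partner → decomposed reagent (k4 = 0.0259 s⁻¹)

- percent here means starting material units held: one side product counts as two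
- run time (epsilon): 30 s

- which of these there is most of at the end, counted by the starting material in it, epsilon (bis adduct / side product / starting material / first product)
- which of these there is most of at the end, counted by the starting material in it, theta (bis adduct / side product / starting material / first product)
- which of these there is most of at the end, counted by the starting material in it, gamma (bis adduct / side product / starting material / first product)
- final amount of the leader among these, as a percentage of the starting material charged, in epsilon
- final amount of the leader among these, as a percentage of the starting material charged, in theta
- final amount of the leader among these, as a percentage of the starting material charged, in gamma

What do you count? Lifetimes of the coupling partner. The two coupling constants are close, so its reactive loss is roughly the first constant times starting material plus first product, and I hold that sum at the charge as an assumption, setting the side step aside since its half-life on first product in epsilon, 6.0 min, is longer than the run. The partner then falls in a pseudo-first-order way at 0.0442 s⁻¹, a constant with no partner charge in it, which gives a lifetime of 22.6 s, and the run lasts 1.33 lifetimes, leaving 26.5% of the partner's own charge.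

And what do you do with that? I form the lifetime times one minus the fraction left, 16.6 s, and call it the effective window, the time for which partner held at its full charge would give the same contact as the decaying partner gives over the whole run. Exposure is the first constant times charged partner times this window: 0.396 in epsilon, 0.792 in theta, 1.58 in gamma.

So who leads? With equal constants, starting material is e to the minus exposure, first product is exposure times that, and bis adduct is the remainder. Epsilon therefore keeps 67.3% starting material, theta keeps 45.3% against 35.9% first product, and gamma holds 47.0% bis adduct against 32.5% first product.

Isn't your sum wrong in gamma? Partly, because bis adduct leaves that sum, and I reckon more of it in gamma than in epsilon, so the partner should outlast my lifetime in gamma and my exposure there leans low.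

The forecast, holding that “the first product never quite leads at these three charges”, named starting material at 66% for epsilon, starting material at 43% for theta and bis adduct at 47% for gamma.

The simulation gives starting material at 66.5% in epsilon, starting material at 44.1% in theta, with first product at 35.9%, and bis adduct at 46.9% in gamma. The partner left of its own charge reads 27%, 28% and 31% in those flasks.

Read back through e to the minus exposure, theta's starting material gives an exposure of 0.819 against my 0.792. A neighbour of theta charged with 10.0 equiv of coupling partner takes the same window of 16.6 s, which gives an exposure of 3.05 and so 4.75% starting material, 14.5% first product and 80.8% bis adduct. That neighbour ends with 3.64% starting material, 13.3% first product and 82.4% bis adduct, and 35.6% of its partner charge remains.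

The constants used here are assumed; what happens was integrated by code.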